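**Plan**

Target numbering (furo[3,2-c][1,2]dioxin-6-one): O1, O2, C3 (peroxy carbon with methyl and hexadecyl), C4, C4a (lactone carbinol carbon), O5, C6 (C=O), C7, C7a.

- Retrosynthesis: open O1–C7a (retro peroxy-Michael) and remove the peroxide at C3 (retro hydroperoxysilylation) to reach butenolide 14. Then cut C7–C6 and O5–C4a together, which excises CO2 from an axially chiral allene (11/12).
- Enabling feature: in the γ-lactone ring the carboxyl unit C6(=O)–O5 bridges C7 and the quaternary C4a across C7a. These three carbons can be an allene, nucleophilic at C7 as a 1-lithioallene and, once carboxylated, a π-electrophile at C4a.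
- Forward order: C18 alkenyl Grignard plus (S)-2-methylglycidol, then diol, alkynol, bromoallene, butenolide ring (step 6), silyl peroxide, 1,2-dioxane ring (step 8).
- Stereochemistry: C4a comes from (S)-2-methylglycidol by a centre-to-axis-to-centre relay (anti-SN2′, then carboxylate delivery to one allene face, net inversion). C7a follows from the cis fusion enforced in the peroxy-Michael closure. C3 forms without control and its epimers are separated at the end.

Key step: step 6

Remark: the peroxy carbon C3 arises from a planar tertiary radical with no facial bias, so 15 and 16 are expected together with their epimers at that carbon, and the epimeric peroxylactone is removed by chromatography after step 8.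

**Step 1**
Reactants: 1 1-bromopentadecane; 2 2,3-dibromoprop-1-ene
Product: 4 2-bromooctadec-1-ene, via pentadecylmagnesium bromide 3 (not isolated)
Conditions: Mg, THF, 40 °C; then 2, CuI (5 mol %), THF, 0 → 25 °C
Reagents that add atoms: none
Why: The Grignard reagent should displace the allylic bromide of 2 under copper catalysis (SN2 and SN2′ attack give the same product) while the vinylic bromide stays intact, a copper-catalysed Grignard allylic alkylation that creates no stereocentre.

**Step 2**
Reactants: 4 2-bromooctadec-1-ene; 5 (S)-2-methylglycidol
Product: 7 (2R)-2-methyl-4-methylideneicosane-1,2-diol, via octadec-1-en-2-ylmagnesium bromide 6 (not isolated)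
Conditions: 4, Mg, THF, 50 °C; 5 pre-treated with n-BuLi (1.0 equiv), THF, −78 °C; combine, CuI (10 mol %), −40 → 0 °C; then 1 M HCl, 0 °C
Reagents that add atoms: none
Why: Copper-catalysed Grignard opening of the 2,2-disubstituted epoxide (as its lithium alkoxide) should occur by SN2 attack at the unsubstituted CH2, so the quaternary carbinol centre of 5 is carried over untouched and is (R) in 7 only through the change in substituent priorities.

**Step 3**
Reactants: 7 (2R)-2-methyl-4-methylideneicosane-1,2-diol
Product: 8 (2R)-2-hydroxy-2-methyl-4-methylideneicosanal
Conditions: SO3·pyridine, DMSO, i-Pr2NEt, CH2Cl2, 0 °C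
Reagents that add atoms: none
Why: The Parikh–Doering oxidation should convert only the primary alcohol, since the tertiary alcohol has no carbinol hydrogen, and under these non-cleaving conditions the 1,2-diol and the stereocentre are not endangered.

**Step 4**
Reactants: 8 (2R)-2-hydroxy-2-methyl-4-methylideneicosanal
Product: 9 (3R)-3-methyl-5-methylidenehenicos-1-yn-3-ol
Conditions: dimethyl (1-diazo-2-oxopropyl)phosphonate, K2CO3, MeOH, 0 → 25 °C
Reagents that add atoms: dimethyl (1-diazo-2-oxopropyl)phosphonate, CC(=O)C(=[N+]=[N-])P(=O)(OC)OC
Why: The Ohira–Bestmann (Seyferth–Gilbert) homologation should turn the aldehyde into the terminal alkyne under mild carbonate conditions that leave the free tertiary alcohol and its configuration untouched.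

**Step 5**
Reactants: 9 (3R)-3-methyl-5-methylidenehenicos-1-yn-3-ol
Product: 11 (Sa)-1-bromo-3-methyl-5-methylidenehenicosa-1,2-diene, via propargylic mesylate 10 (not isolated)
Conditions: n-BuLi (1.05 equiv), THF, −78 °C; MsCl, −78 °C; then LiCuBr2 (from CuBr and LiBr), THF, −78 → −20 °C
Reagents that add atoms: lithium dibromocuprate LiCuBr2, [Li+].Br[Cu-]Br
Why: The bromocuprate should displace the in situ mesylate by anti-SN2′ attack at the alkyne terminus (monovalent copper adds anti to the leaving group, then reductive elimination), the known propargyl-to-allenyl substitution of propargylic sulfonates, so the (R)-carbinol centre is translated into the (Sa)-axis.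

**Step 6**
Reactants: 11 (Sa)-1-bromo-3-methyl-5-methylidenehenicosa-1,2-diene
Product: 14 (5S)-5-methyl-5-(2-methylideneoctadecyl)furan-2(5H)-one, via lithioallene 12 (not isolated), via allenoic acid 13 (not isolated)
Conditions: t-BuLi (2.05 equiv), Et2O, −95 °C, 10 min; CO2 (dry gas), −95 → −40 °C; 1 M HCl, extraction (crude 13 not purified); AgNO3 (10 mol %), acetone, 25 °C, dark
Reagents that add atoms: carbon dioxide, O=C=O
Why: Bromine–lithium exchange at −95 °C should give the 1-lithioallene 12 with retention at the sp2 carbon, and this hard C(sp2)–Li nucleophile should take up CO2 at the lithiated carbon and not at the fully substituted γ-carbon, which forms the C7–C6 bond and keeps the allene axis. Monovalent silver then binds the distal allene π-bond of acid 13, the carboxylate oxygen adds to the terminal allene carbon anti to silver and protodemetalation follows, which forms the O5–C4a bond and closes the butenolide by a 5-endo-trig cyclisation. The closest known reaction types are the carboxylation of 1-lithioallenes and the silver-catalysed cycloisomerisation of 2,3-allenoic acids with axis-to-centre chirality transfer; together they amount to a formal (3+2) union of CO2 with the C7–C7a–C4a allene unit. The new quaternary stereocentre is controlled by the allene axis alone, because the carboxyl group can reach only the π-face of the terminal carbon on its own side, so the (Sa)-acid should give the (S)-lactone, a net inversion of the propargylic centre of 9. The step needs α- over γ-carboxylation, configurational integrity of 12 and chemoselectivity over the isolated 1,1-disubstituted alkene; the quaternary γ-carbon, the low temperature with short residence time, and the fact that the remote alkene cannot reach the carboxylate in a small ring should secure these.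

**Step 7**
Reactants: 14 (5S)-5-methyl-5-(2-methylideneoctadecyl)furan-2(5H)-one
Product: 15 (5S)-5-methyl-5-[(2R)-2-methyl-2-(triethylsilylperoxy)octadecyl]furan-2(5H)-one (formed together with its side-chain C2 epimer)
Conditions: Co(thd)2 [cobalt bis(2,2,6,6-tetramethylheptane-3,5-dionate)] (10 mol %), O2 (1 atm), Et3SiH (2 equiv), 1,2-dichloroethane, 25 °C
Reagents that add atoms: dioxygen, O=O; triethylsilane, CC[SiH](CC)CC
Why: In this Isayama–Mukaiyama hydroperoxysilylation a cobalt hydride should transfer a hydrogen atom to the electron-rich 1,1-disubstituted alkene in preference to the electron-poor, β-hindered butenolide, and the tertiary radical should trap O2 and be silylated at the Markovnikov carbon; the planar radical has no facial bias, so the new peroxy centre is expected as both epimers.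

**Step 8**
Reactants: 15 (5S)-5-methyl-5-[(2R)-2-methyl-2-(triethylsilylperoxy)octadecyl]furan-2(5H)-one
Product: 17 (3R,4aS,7aS)-3-hexadecyl-3,4a-dimethyl-3,4,4a,7a-tetrahydrofuro[3,2-c][1,2]dioxin-6(7H)-one, via hydroperoxide 16 (not isolated)
Conditions: TBAF (1.1 equiv), AcOH (1.1 equiv), THF, 0 °C; then Et2NH (0.3 equiv), CF3CH2OH, 25 °C; SiO2 chromatography
Reagents that add atoms: none
Why: Fluoride should free the hydroperoxide, which under amine catalysis adds to the butenolide β-carbon in a 6-exo-trig peroxy-Michael addition; the three-atom tether from the quaternary carbon can reach only the face on which it sits, so the ring fusion is cis and C7a is set (S) by C4a, and the target is separated from its C3 epimer by chromatography.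

**Compound list**

1 | 1-bromopentadecane | CCCCCCCCCCCCCCCBr | starting material
2 | 2,3-dibromoprop-1-ene | C=C(Br)CBr | starting material
3 | pentadecylmagnesium bromide | CCCCCCCCCCCCCCC[Mg]Br | intermediate
4 | 2-bromooctadec-1-ene | C=C(Br)CCCCCCCCCCCCCCCC | intermediate
5 | (S)-2-methylglycidol, [(2S)-2-methyloxiran-2-yl]methanol | OC[C@@]1(C)CO1 | starting material
6 | octadec-1-en-2-ylmagnesium bromide | C=C([Mg]Br)CCCCCCCCCCCCCCCC | intermediate
7 | (2R)-2-methyl-4-methylideneicosane-1,2-diol | OC[C@](C)(O)CC(=C)CCCCCCCCCCCCCCCC | intermediate
8 | (2R)-2-hydroxy-2-methyl-4-methylideneicosanal | O=C[C@](C)(O)CC(=C)CCCCCCCCCCCCCCCC | intermediate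
9 | (3R)-3-methyl-5-methylidenehenicos-1-yn-3-ol | C#C[C@](C)(O)CC(=C)CCCCCCCCCCCCCCCC | intermediate
10 | (3R)-3-methyl-5-methylidenehenicos-1-yn-3-yl methanesulfonate | C#C[C@](C)(OS(C)(=O)=O)CC(=C)CCCCCCCCCCCCCCCC | intermediate
11 | (Sa)-1-bromo-3-methyl-5-methylidenehenicosa-1,2-diene | BrC([H])=[C@@]=C(C)CC(=C)CCCCCCCCCCCCCCCC | intermediate
12 | (Sa)-(3-methyl-5-methylidenehenicosa-1,2-dien-1-yl)lithium | [Li]C([H])=[C@@]=C(C)CC(=C)CCCCCCCCCCCCCCCC | intermediate
13 | (Sa)-4-methyl-6-methylidenedocosa-2,3-dienoic acid | OC(=O)C([H])=[C@@]=C(C)CC(=C)CCCCCCCCCCCCCCCC | intermediate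
14 | (5S)-5-methyl-5-(2-methylideneoctadecyl)furan-2(5H)-one | C=C(CCCCCCCCCCCCCCCC)C[C@]1(C)OC(=O)C=C1 | intermediate
15 | (5S)-5-methyl-5-[(2R)-2-methyl-2-(triethylsilylperoxy)octadecyl]furan-2(5H)-one, formed together with its (2S)-side-chain epimer | CCCCCCCCCCCCCCCC[C@@](C)(OO[Si](CC)(CC)CC)C[C@]1(C)OC(=O)C=C1 | intermediate
16 | (5S)-5-[(2R)-2-hydroperoxy-2-methyloctadecyl]-5-methylfuran-2(5H)-one, formed together with its (2S)-side-chain epimer | CCCCCCCCCCCCCCCC[C@@](C)(OO)C[C@]1(C)OC(=O)C=C1 | intermediate
17 | (3R,4aS,7aS)-3-hexadecyl-3,4a-dimethyl-3,4,4a,7a-tetrahydrofuro[3,2-c][1,2]dioxin-6(7H)-one | CCCCCCCCCCCCCCCC[C@]1(C)C[C@]2(C)OC(=O)C[C@@H]2OO1 | target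

**Step count and risks**

Total steps: 8. Longest linear sequence: 8 steps (1 to 17).

Risk 1, step 6. The lithioallene may lose its axial configuration by inversion through its propargyl-type resonance form, may be carboxylated at the γ-carbon, or the base may abstract the proton geminal to bromine in place of exchange. Fallback: set out from 11 and replace the organolithium by a palladium-catalysed hydroxycarbonylation of the C(sp2)–Br bond (Pd(PPh3)4, CO 5 bar, i-Pr2NEt, THF–H2O, 40 °C). Oxidative addition to zerovalent palladium with retention, CO insertion and hydrolysis of the acylpalladium should give 13 after acidification. The route is rejoined at 13 for the silver-mediated closure to 14; no new compound arises.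

Risk 2, step 5. The tertiary mesylate may ionise before substitution, or the bromoallene may racemise by repeated copper-bromide SN2′ exchange, so that stereochemical fidelity is eroded; a propargylic bromide may also form. Fallback: set out from 9 and convert it (n-BuLi, ClCO2Me, THF, −78 °C) into (3R)-3-methyl-5-methylidenehenicos-1-yn-3-yl methyl carbonate F1. Carbonylation of F1 (Pd(PPh3)4, CO 1–5 bar, THF–H2O 5:1, 25 °C) should proceed by anti-SN2′ oxidative addition of zerovalent palladium, retentive CO insertion and hydrolysis, the known carbonylation of propargylic carbonates to 2,3-dienoic acids. This gives the same (Sa)-acid and comes back to the route at 13, bypassing 10 to 12.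

Risk 3, step 7. Hydrogen-atom transfer may occur to the butenolide C=C, or the peroxide may be reduced further to the tertiary alcohol or silyl ether. Fallback: set out from 14 and use ionic Markovnikov hydroperoxymercuration (Hg(OAc)2, H2O2 in Et2O, 0 °C) to the {2-hydroperoxy-2-{[(2S)-2-methyl-5-oxo-2,5-dihydrofuran-2-yl]methyl}octadecyl}mercury acetate F2, as both epimers at the peroxy carbon. Hydride demercuration (NaBH4, aq. NaOH, 0 °C, short contact) should give hydroperoxide 16, and the route is rejoined at 16 for the amine-catalysed ring closure of step 8.

**Further compounds**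

F1 | step 5 | (3R)-3-methyl-5-methylidenehenicos-1-yn-3-yl methyl carbonate | C#C[C@](C)(OC(=O)OC)CC(=C)CCCCCCCCCCCCCCCC
F0 | step 6 | none | none
F2 | step 7 | {2-hydroperoxy-2-{[(2S)-2-methyl-5-oxo-2,5-dihydrofuran-2-yl]methyl}octadecyl}mercury acetate (both epimers at the peroxy carbon) | CC(=O)O[Hg]CC(OO)(CCCCCCCCCCCCCCCC)C[C@]1(C)OC(=O)C=C1
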